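**Retrosynthetic overview**

- The strategy rests on ring A, the 2,3-dihydrofuran (O, C1, C2, C3, C4), whose enol ether C1(–O–C4)=C2 bridges the ten-membered carbocycle C1–C10. C4 and C10 sit 1,4 across the ring oxygen, so each is made in its own fragment, the two are joined as the ester C1(=O)–O–C4, and that ester is converted into the enol ether by titanium-mediated carbonyl–olefin metathesis with the allyl group on C4 (C3, C2).
- C4 comes from (R)-2-methylglycidol (vinyl Grignard opening); C10 is set by a copper–bis(oxazoline) Mukaiyama aldol on the pyruvate ester of the C4 alcohol.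
- C7–C8: Nozaki–Hiyama–Kishi coupling of the C8 aldehyde with 3-bromo-4-iodofuran-2(5H)-one (ring B, brought in preformed), then oxidation and CBS reduction for 8S. C13 is added last by Stille hydroxymethylation of the C11 bromide.
- C5=C6: the ten-membered ring (ring C) is closed by intramolecular vinylogous aldol–elimination, so that the ring itself forces C4 cis to C7 (5E), which an open-chain condensation would not give. Ring order: A (step 9), B attached (step 13), C (step 19).

Key step: step 9

Remark on numbering: C1 is the enol ether carbon, C4 and C10 the oxygenated quaternary carbons (methyls C15 and C14), C5=C6 the ylidene, C7=C11 the butenolide alkene, C8 the acetoxy carbon, C12 the lactone carbonyl, C13 the acetoxymethyl carbon. In these locants the target is 4S,5E,8S,10S.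

Remark on protecting groups: only silyl ethers pass through the key step and all are later removed with fluoride, because a benzyl-type ether would need DDQ, which the electron-rich enol ether is not expected to survive. C13 is introduced after ring closure because an oxygen leaving group on C13 would be expelled from the butenolide dienolate.

Assumption: from 17 onward the enol ethers are chromatographed on triethylamine-deactivated silica and kept away from protic acid.

**Step 1**
Reactants: 1 (R)-2-methylglycidol
Product: 2 tert-butyldimethyl{[(2S)-2-methyloxiran-2-yl]methoxy}silane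
Conditions: TBSCl, imidazole, DMF, 0 °C to rt
Reagents that add atoms: tert-butyldimethylsilyl chloride, CC(C)(C)[Si](C)(C)Cl
Why: Imidazole-promoted silylation of the primary alcohol leaves the epoxide and the quaternary centre untouched; the descriptor changes from R to S only because the CIP ranking of the two CH2O arms is reversed.

**Step 2**
Reactants: 2 silyl glycidyl ether; 3 vinylmagnesium bromide
Product: 4 (2S)-1-[(tert-butyldimethylsilyl)oxy]-2-methylpent-4-en-2-ol
Conditions: CuI (10 mol%), THF, −30 to 0 °C
Reagents that add atoms: none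
Why: Copper-catalysed Grignard opening (SN2) of the 2,2-disubstituted epoxide occurs at its unhindered CH2 terminus, so the C4 centre is carried over unchanged and the allyl group that supplies C3 and C2 is installed.

**Step 3**
Reactants: 4 tertiary alcohol; 5 pyruvic acid
Product: 7 (2S)-1-[(tert-butyldimethylsilyl)oxy]-2-methylpent-4-en-2-yl 2-oxopropanoate, via pyruvoyl chloride 6 (not isolated)
Conditions: 5, Cl2CHOCH3, 50 °C; then 4, pyridine, DMAP (cat.), CH2Cl2, −20 to 0 °C
Reagents that add atoms: none
Why: Acylation of the tertiary alcohol with the small, very electrophilic α-keto acid chloride (made from the acid with dichloromethyl methyl ether) is the dependable way to esterify a hindered alcohol with pyruvic acid.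

**Step 4**
Reactants: 8 S-tert-butyl thioacetate
Product: 9 1-(tert-butylsulfanyl)-1-[(trimethylsilyl)oxy]ethene
Conditions: LDA, THF, −78 °C; TMSCl
Reagents that add atoms: chlorotrimethylsilane, C[Si](C)(C)Cl
Why: Kinetic deprotonation and O-silylation of the thioester enolate give the silyl ketene thioacetal used as Mukaiyama nucleophile.

**Step 5**
Reactants: 7 pyruvate ester; 9 silyl ketene thioacetal
Product: 11 (2S)-1-[(tert-butyldimethylsilyl)oxy]-2-methylpent-4-en-2-yl (2S)-4-(tert-butylsulfanyl)-2-hydroxy-2-methyl-4-oxobutanoate, via trimethylsilyl ether 10 (not isolated)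
Conditions: Cu(OTf)2 (10 mol%), 2,2'-(propane-2,2-diyl)bis[(4S)-4-tert-butyl-4,5-dihydrooxazole] (11 mol%), THF, −78 °C; then 1 M HCl, THF, 0 °C
Reagents that add atoms: none
Why: Catalytic enantioselective Mukaiyama aldol addition to a pyruvate ester: the keto ester chelates divalent copper in a square-planar bis(oxazoline) complex whose tert-butyl groups shield the re face of the ketone, so the enolsilane adds to the si face and sets C10 as S under catalyst control (the remote C4 centre and the weakly coordinating silyl ether should not interfere), and the acidic work-up cleaves the tertiary trimethylsilyl ether.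

**Step 6**
Reactants: 11 hydroxy thioester
Product: 12 (2S)-1-[(tert-butyldimethylsilyl)oxy]-2-methylpent-4-en-2-yl (2S)-4-(tert-butylsulfanyl)-2-methyl-4-oxo-2-[(triethylsilyl)oxy]butanoate
Conditions: TESOTf, 2,6-lutidine, CH2Cl2, −78 to 0 °C
Reagents that add atoms: triethylsilyl trifluoromethanesulfonate, CC[Si](CC)(CC)OS(=O)(=O)C(F)(F)F
Why: Silyl triflate with 2,6-lutidine is the standard silylation of a hindered tertiary α-hydroxy ester.

**Step 7**
Reactants: 12 thioester
Product: 14 (2S)-1-[(tert-butyldimethylsilyl)oxy]-2-methylpent-4-en-2-yl (2S)-4-hydroxy-2-methyl-2-[(triethylsilyl)oxy]butanoate, via aldehyde 13 (not isolated)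
Conditions: DIBAL-H, CH2Cl2, −78 °C; then MeOH, NaBH4, −78 to 0 °C
Reagents that add atoms: none
Why: Chemoselective hydride reduction: the thioester is far more electrophilic than the tertiary alkyl ester flanked by two fully substituted carbons, so DIBAL-H at −78 °C takes it to the aldehyde and NaBH4 to the primary alcohol, which is silylated at once in step 8 to forestall lactonisation.

**Step 8**
Reactants: 14 primary alcohol
Product: 15 (2S)-1-[(tert-butyldimethylsilyl)oxy]-2-methylpent-4-en-2-yl (2S)-2-methyl-2,4-bis[(triethylsilyl)oxy]butanoate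
Conditions: TESCl, imidazole, CH2Cl2, 0 °C
Reagents that add atoms: chlorotriethylsilane, CC[Si](Cl)(CC)CC
Why: Imidazole-promoted silylation of the primary alcohol gives the unhindered primary triethylsilyl ether, the most labile of the three silyl ethers, which can be removed first after the key step.

**Step 9**
Reactants: 15 tertiary homoallylic ester
Product: 17 tert-butyl{[(2S)-5-[(2S)-2,4-bis(triethylsilyloxy)butan-2-yl]-2-methyl-2,3-dihydrofuran-2-yl]methoxy}dimethylsilane, via titanium alkylidene 16 (not isolated)
Conditions: TiCl4, TMEDA, Zn, PbCl2 (cat.), CH3CHBr2, THF/CH2Cl2, 0 to 65 °C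
Reagents that add atoms: none
Why: Low-valent titanium made from TiCl4, Zn and TMEDA with catalytic PbCl2 converts CH3CHBr2 into a titanium ethylidene, which first exchanges with the unhindered terminal alkene ([2+2] addition and cycloreversion, propene lost) to place titanium on C2 (16); this tethered alkylidene then adds across the ester carbonyl to a bicyclic oxatitanacyclobutane whose cycloreversion expels a titanium oxo species and leaves C1=C2. The closest known reaction is the olefinic ester cyclisation with Takai–Utimoto titanium alkylidenes, which turns ω-alkenyl esters into cyclic enol ethers in one flask. Ring A (O, C1, C2, C3, C4) closes by intramolecular carbonyl olefination, a five-membered ring closure in which the alkylidene carbon C2 reaches the carbonyl carbon C1 three atoms away through C3, C4 and the ring oxygen. No stereocentre is formed or touched; C4 and C10 are carried in from steps 2 and 5. The step needs the alkene-first pathway to win over intermolecular ethylidenation of the carbonyl and over oligomerisation, which the shielding of the ester by its two fully substituted neighbours and the short tether should secure; the silyl ethers are inert to the reagent.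

**Step 10**
Reactants: 17 dihydrofuran
Product: 18 (3S)-3-[(2S)-2-{[(tert-butyldimethylsilyl)oxy]methyl}-2-methyl-2,3-dihydrofuran-5-yl]-3-[(triethylsilyl)oxy]butan-1-ol
Conditions: TBAF (1.05 equiv), THF, −20 °C
Reagents that add atoms: none
Why: Fluoride desilylation with steric gradation: the unhindered primary triethylsilyl ether is cleaved well before the neopentyl TBS ether and the tertiary triethylsilyl ether, and the basic medium cannot harm the enol ether.

**Step 11**
Reactants: 18 primary alcohol
Product: 19 (3S)-3-[(2S)-2-{[(tert-butyldimethylsilyl)oxy]methyl}-2-methyl-2,3-dihydrofuran-5-yl]-3-[(triethylsilyl)oxy]butanal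
Conditions: Dess–Martin periodinane, NaHCO3, CH2Cl2, 0 °C
Reagents that add atoms: none
Why: Dess–Martin oxidation buffered with bicarbonate gives the C8 aldehyde without protic acid that could hydrate the enol ether.

**Step 12**
Reactants: 20 3,4-dibromofuran-2(5H)-one
Product: 21 3-bromo-4-iodofuran-2(5H)-one
Conditions: NaI, acetone, reflux
Reagents that add atoms: sodium iodide, [Na+].[I-]
Why: Vinylic Finkelstein exchange by conjugate addition–elimination is possible only at the β-carbon of the butenolide and is driven by precipitation of NaBr.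

**Step 13**
Reactants: 19 C8 aldehyde; 21 bromo-iodo-butenolide
Product: 22 3-bromo-4-{(3S)-3-[(2S)-2-{[(tert-butyldimethylsilyl)oxy]methyl}-2-methyl-2,3-dihydrofuran-5-yl]-1-hydroxy-3-[(triethylsilyl)oxy]butyl}furan-2(5H)-one (both C8 epimers)
Conditions: CrCl2, NiCl2 (cat.), DMSO, rt
Reagents that add atoms: none
Why: Nozaki–Hiyama–Kishi coupling: nickel inserts into the C–I bond much faster than into the α C–Br bond and the vinylchromium species formed by transmetallation adds only to the aldehyde; C8 forms without control, which does not matter because step 14 removes it.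

**Step 14**
Reactants: 22 allylic alcohols
Product: 23 3-bromo-4-{(3S)-3-[(2S)-2-{[(tert-butyldimethylsilyl)oxy]methyl}-2-methyl-2,3-dihydrofuran-5-yl]-3-[(triethylsilyl)oxy]butanoyl}furan-2(5H)-one
Conditions: Dess–Martin periodinane, NaHCO3, CH2Cl2, 0 °C to rt
Reagents that add atoms: none
Why: Dess–Martin oxidation of the allylic alcohol to the ketone erases the uncontrolled C8 centre.

**Step 15**
Reactants: 23 ketone
Product: 24 3-bromo-4-{(1S,3S)-3-[(2S)-2-{[(tert-butyldimethylsilyl)oxy]methyl}-2-methyl-2,3-dihydrofuran-5-yl]-1-hydroxy-3-[(triethylsilyl)oxy]butyl}furan-2(5H)-one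
Conditions: (R)-2-methyl-CBS-oxazaborolidine (0.5 equiv), catecholborane, toluene, −78 °C
Reagents that add atoms: none
Why: Corey–Bakshi–Shibata reduction: the ketone binds the (R)-oxazaborolidine with its larger flank (the fully substituted butenolide carbon C7) turned away from the catalyst, so hydride is delivered to the face that gives the 8S alcohol under reagent control, and catecholborane at −78 °C leaves the enol ether alone.

**Step 16**
Reactants: 24 (8S)-alcohol
Product: 25 (1S,3S)-1-(4-bromo-5-oxo-2,5-dihydrofuran-3-yl)-3-[(2S)-2-{[(tert-butyldimethylsilyl)oxy]methyl}-2-methyl-2,3-dihydrofuran-5-yl]-3-[(triethylsilyl)oxy]butyl acetate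
Conditions: Ac2O, pyridine, DMAP (cat.), CH2Cl2, 0 °C
Reagents that add atoms: acetic anhydride, CC(=O)OC(C)=O
Why: DMAP-catalysed acetylation of the only free hydroxyl installs the C8 acetate of the target, which is also the one protecting group here that fluoride leaves in place.

**Step 17**
Reactants: 25 acetate
Product: 26 (1S,3S)-1-(4-bromo-5-oxo-2,5-dihydrofuran-3-yl)-3-hydroxy-3-[(2S)-2-(hydroxymethyl)-2-methyl-2,3-dihydrofuran-5-yl]butyl acetate
Conditions: TBAF, AcOH (1:1), THF, rt
Reagents that add atoms: none
Why: Acetate-buffered fluoride desilylation removes the neopentyl TBS ether and the tertiary triethylsilyl ether, while the near-neutral medium spares the acetate, the lactone and the enol ether.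

**Step 18**
Reactants: 26 diol
Product: 27 (1S,3S)-1-(4-bromo-5-oxo-2,5-dihydrofuran-3-yl)-3-[(2S)-2-formyl-2-methyl-2,3-dihydrofuran-5-yl]-3-hydroxybutyl acetate
Conditions: Dess–Martin periodinane, NaHCO3, CH2Cl2, 0 °C
Reagents that add atoms: none
Why: Dess–Martin oxidation of the neopentyl primary alcohol gives the non-enolisable C5 aldehyde; the tertiary C10 hydroxyl cannot be oxidised.

**Step 19**
Reactants: 27 seco aldehyde
Product: 30 bromo macrocycle (4S,5E,8S,10S; the target skeleton with Br on C11 in place of C13 and OSiEt3 on C10), via silyloxyfuran 28 (not isolated), via aldol silyl ether 29 (not isolated)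
Conditions: TESOTf, Et3N, CH2Cl2 (1 mM), −78 °C to rt; then DBU, rt
Reagents that add atoms: triethylsilyl trifluoromethanesulfonate, CC[Si](CC)(CC)OS(=O)(=O)C(F)(F)F
Why: Silylative vinylogous Mukaiyama aldol ring closure followed by E1cB elimination: the silyl triflate and amine cap the tertiary hydroxyl, turn the butenolide into its 2-silyloxyfuran 28 and activate the non-enolisable aldehyde, furan carbon C6 attacks C5 at high dilution, and DBU then expels the C5 silyloxy group through the furanolate; because the new alkene lies inside the ten-membered ring it can only form with C4 cis to C7 (5E), and the transient C5 and C6 centres of 29 are lost.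

**Step 20**
Reactants: 30 silylated macrocycle
Product: 31 bromo macrocycle with free C10 hydroxyl (4S,5E,8S,10S)
Conditions: TBAF, AcOH (1:1), THF, 0 °C to rt
Reagents that add atoms: none
Why: Buffered fluoride desilylation cleaves the tertiary triethylsilyl ether without touching the acetate, the enol lactone or the enol ether.

**Step 21**
Reactants: 31 vinyl bromide
Product: 32 13-hydroxy compound (the target lacking the C13 acetyl group)
Conditions: Bu3SnCH2OH, Pd2(dba)3 (5 mol%), AsPh3, CuI, NMP, 50 °C
Reagents that add atoms: (tributylstannyl)methanol, CCCC[Sn](CO)(CCCC)CCCC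
Why: Stille cross-coupling (hydroxymethylation): zerovalent palladium inserts into the vinyl C–Br bond α to the lactone carbonyl and the stannane transfers its CH2OH group, while the tetrasubstituted, electron-poor C7=C11 alkene should be too hindered for the C8 acetate to ionise to an allylpalladium species.

**Step 22**
Reactants: 32 primary alcohol
Product: 33 target, CNP0144020.1
Conditions: Ac2O, pyridine, DMAP (cat.), CH2Cl2, 0 °C
Reagents that add atoms: acetic anhydride, CC(=O)OC(C)=O
Why: Acetylation of the primary allylic alcohol; the tertiary C10 hydroxyl does not react under these conditions, so the target should result directly.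

**Compound list**

1 | (R)-2-methylglycidol, [(2R)-2-methyloxiran-2-yl]methanol | OC[C@]1(C)CO1 | starting material
2 | tert-butyldimethyl{[(2S)-2-methyloxiran-2-yl]methoxy}silane | CC(C)(C)[Si](C)(C)OC[C@]1(C)CO1 | intermediate
3 | vinylmagnesium bromide | C=C[Mg]Br | starting material
4 | (2S)-1-[(tert-butyldimethylsilyl)oxy]-2-methylpent-4-en-2-ol | CC(C)(C)[Si](C)(C)OC[C@](O)(C)CC=C | intermediate
5 | pyruvic acid | CC(=O)C(O)=O | starting material
6 | pyruvoyl chloride | CC(=O)C(Cl)=O | intermediate (not isolated)
7 | (2S)-1-[(tert-butyldimethylsilyl)oxy]-2-methylpent-4-en-2-yl 2-oxopropanoate | CC(C)(C)[Si](C)(C)OC[C@](OC(=O)C(C)=O)(C)CC=C | intermediate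
8 | S-tert-butyl thioacetate | CC(=O)SC(C)(C)C | starting material
9 | 1-(tert-butylsulfanyl)-1-[(trimethylsilyl)oxy]ethene | C=C(O[Si](C)(C)C)SC(C)(C)C | intermediate
10 | trimethylsilyl ether of 11 (4S,10S) | CC(C)(C)[Si](C)(C)OC[C@](OC(=O)[C@@](C)(O[Si](C)(C)C)CC(=O)SC(C)(C)C)(C)CC=C | intermediate (not isolated)
11 | (2S)-1-[(tert-butyldimethylsilyl)oxy]-2-methylpent-4-en-2-yl (2S)-4-(tert-butylsulfanyl)-2-hydroxy-2-methyl-4-oxobutanoate | CC(C)(C)[Si](C)(C)OC[C@](OC(=O)[C@@](C)(O)CC(=O)SC(C)(C)C)(C)CC=C | intermediate
12 | triethylsilyl ether of 11 (4S,10S) | CC(C)(C)[Si](C)(C)OC[C@](OC(=O)[C@@](C)(O[Si](CC)(CC)CC)CC(=O)SC(C)(C)C)(C)CC=C | intermediate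
13 | (2S)-1-[(tert-butyldimethylsilyl)oxy]-2-methylpent-4-en-2-yl (2S)-2-methyl-4-oxo-2-[(triethylsilyl)oxy]butanoate | CC(C)(C)[Si](C)(C)OC[C@](OC(=O)[C@@](C)(O[Si](CC)(CC)CC)CC=O)(C)CC=C | intermediate (not isolated)
14 | (2S)-1-[(tert-butyldimethylsilyl)oxy]-2-methylpent-4-en-2-yl (2S)-4-hydroxy-2-methyl-2-[(triethylsilyl)oxy]butanoate | CC(C)(C)[Si](C)(C)OC[C@](OC(=O)[C@@](C)(O[Si](CC)(CC)CC)CCO)(C)CC=C | intermediate
15 | (2S)-1-[(tert-butyldimethylsilyl)oxy]-2-methylpent-4-en-2-yl (2S)-2-methyl-2,4-bis[(triethylsilyl)oxy]butanoate (key-step precursor) | CC(C)(C)[Si](C)(C)OC[C@](OC(=O)[C@@](C)(O[Si](CC)(CC)CC)CCO[Si](CC)(CC)CC)(C)CC=C | intermediate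
16 | titanium alkylidene of 15 (titanium on C2; TMEDA ligand not shown) | CC(C)(C)[Si](C)(C)OC[C@](OC(=O)[C@@](C)(O[Si](CC)(CC)CC)CCO[Si](CC)(CC)CC)(C)CC=[Ti](Cl)Cl | intermediate (not isolated)
17 | tert-butyl{[(2S)-5-[(2S)-2,4-bis(triethylsilyloxy)butan-2-yl]-2-methyl-2,3-dihydrofuran-2-yl]methoxy}dimethylsilane (key-step product) | CC(C)(C)[Si](C)(C)OC[C@]1(C)CC=C(O1)[C@@](C)(O[Si](CC)(CC)CC)CCO[Si](CC)(CC)CC | intermediate
18 | (3S)-3-[(2S)-2-{[(tert-butyldimethylsilyl)oxy]methyl}-2-methyl-2,3-dihydrofuran-5-yl]-3-[(triethylsilyl)oxy]butan-1-ol | CC(C)(C)[Si](C)(C)OC[C@]1(C)CC=C(O1)[C@@](C)(O[Si](CC)(CC)CC)CCO | intermediate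
19 | (3S)-3-[(2S)-2-{[(tert-butyldimethylsilyl)oxy]methyl}-2-methyl-2,3-dihydrofuran-5-yl]-3-[(triethylsilyl)oxy]butanal | CC(C)(C)[Si](C)(C)OC[C@]1(C)CC=C(O1)[C@@](C)(O[Si](CC)(CC)CC)CC=O | intermediate
20 | 3,4-dibromofuran-2(5H)-one | O=C1OCC(Br)=C1Br | starting material
21 | 3-bromo-4-iodofuran-2(5H)-one | O=C1OCC(I)=C1Br | intermediate
22 | C8 carbinol, both epimers (4S,10S) | CC(C)(C)[Si](C)(C)OC[C@]1(C)CC=C(O1)[C@@](C)(O[Si](CC)(CC)CC)CC(O)C2=C(Br)C(=O)OC2 | intermediate
23 | C8 ketone (4S,10S) | CC(C)(C)[Si](C)(C)OC[C@]1(C)CC=C(O1)[C@@](C)(O[Si](CC)(CC)CC)CC(=O)C2=C(Br)C(=O)OC2 | intermediate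
24 | (8S)-alcohol (4S,8S,10S) | CC(C)(C)[Si](C)(C)OC[C@]1(C)CC=C(O1)[C@@](C)(O[Si](CC)(CC)CC)C[C@H](O)C2=C(Br)C(=O)OC2 | intermediate
25 | (8S)-acetate (4S,8S,10S) | CC(C)(C)[Si](C)(C)OC[C@]1(C)CC=C(O1)[C@@](C)(O[Si](CC)(CC)CC)C[C@H](OC(C)=O)C2=C(Br)C(=O)OC2 | intermediate
26 | (1S,3S)-1-(4-bromo-5-oxo-2,5-dihydrofuran-3-yl)-3-hydroxy-3-[(2S)-2-(hydroxymethyl)-2-methyl-2,3-dihydrofuran-5-yl]butyl acetate | OC[C@]1(C)CC=C(O1)[C@@](C)(O)C[C@H](OC(C)=O)C2=C(Br)C(=O)OC2 | intermediate
27 | (1S,3S)-1-(4-bromo-5-oxo-2,5-dihydrofuran-3-yl)-3-[(2S)-2-formyl-2-methyl-2,3-dihydrofuran-5-yl]-3-hydroxybutyl acetate | O=C[C@]1(C)CC=C(O1)[C@@](C)(O)C[C@H](OC(C)=O)C2=C(Br)C(=O)OC2 | intermediate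
28 | (1S,3S)-1-{4-bromo-5-[(triethylsilyl)oxy]furan-3-yl}-3-[(2S)-2-formyl-2-methyl-2,3-dihydrofuran-5-yl]-3-[(triethylsilyl)oxy]butyl acetate | O=C[C@]1(C)CC=C(O1)[C@@](C)(O[Si](CC)(CC)CC)C[C@H](OC(C)=O)c2coc(O[Si](CC)(CC)CC)c2Br | intermediate (not isolated)
29 | macrocyclic aldol silyl ether (C5–OSiEt3, C6–H; mixture at C5 and C6; 4S,8S,10S) | BrC1=C2C(C(O[Si](CC)(CC)CC)[C@]3(C)CC=C(O3)[C@@](C)(O[Si](CC)(CC)CC)C[C@@H]2OC(C)=O)OC1=O | intermediate (not isolated)
30 | bromo macrocycle with C10–OSiEt3 (4S,5E,8S,10S) | BrC1=C2/C(=C\[C@]3(C)CC=C(O3)[C@@](C)(O[Si](CC)(CC)CC)C[C@@H]2OC(C)=O)OC1=O | intermediate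
31 | bromo macrocycle with free C10–OH (4S,5E,8S,10S) | BrC1=C2/C(=C\[C@]3(C)CC=C(O3)[C@@](C)(O)C[C@@H]2OC(C)=O)OC1=O | intermediate
32 | 13-hydroxy compound (4S,5E,8S,10S) | OCC1=C2/C(=C\[C@]3(C)CC=C(O3)[C@@](C)(O)C[C@@H]2OC(C)=O)OC1=O | intermediate
33 | CNP0144020.1 (4S,5E,8S,10S) | CC(=O)OCC1=C2/C(=C\[C@]3(C)CC=C(O3)[C@@](C)(O)C[C@@H]2OC(C)=O)OC1=O | target

**Step count and risks**

Total: 22 steps. Longest linear sequence: 20 steps (steps 1–3, 5–11 and 13–22, from 1).

Steps most likely to fail:

1. Step 9. The reduced titanium alkylidene may not engage a carbonyl that lies between two fully substituted carbons, so the tethered alkylidene would be quenched, or only open-chain ethylidenation and alkene exchange products would form. Fallback: from 15, methylenation with the Tebbe reagent Cp2Ti(μ-CH2)(μ-Cl)AlMe2 (THF, pyridine, −40 to 0 °C) should give the acyclic enol ether F1. Ring-closing olefin metathesis of its two terminal alkenes with the second-generation Grubbs catalyst (toluene, 60 °C, ethene lost) then closes ring A, and the route is rejoined at 17.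

2. Step 19. Closure of a strained medium ring by an aldol addition may be outrun by intermolecular aldol oligomerisation or by simple silylation, and the C8 acetate could ionise at the silyloxyfuran stage. Fallback (the two C–C bonds made in the reverse order, ring closed by the Nozaki–Hiyama–Kishi reaction):
   - From 17, excess TBAF (THF, rt) removes all three silyl groups to give the triol F2.
   - TESCl (1 equiv), 2,6-lutidine, CH2Cl2, −78 °C silylates only the unhindered C8 hydroxyl to give the mono-silyl ether F3.
   - Dess–Martin oxidation (NaHCO3) gives the C5 aldehyde F4.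
   - TESOTf and Et3N (CH2Cl2, −78 °C) in the presence of 21 cap the C10 hydroxyl and effect an intermolecular vinylogous Mukaiyama aldol addition to the aldol silyl ether F5 (mixture at C5 and C6; both centres are lost later).
   - HF·pyridine with pyridine (THF, 0 °C) frees only the primary C8 hydroxyl to give the alcohol F6, which Dess–Martin periodinane oxidises to the C8 aldehyde F7.
   - CrCl2 with catalytic NiCl2 in DMSO/THF at high dilution closes the ring at C7–C8 to the macrocyclic carbinol F8.
   - DBU eliminates the C5 silyloxy group inside the ring to the ylidene carbinol F9, with the same ring-enforced 5E geometry.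
   - The C8 epimers of F9 are separated: the 8S epimer is acetylated (Ac2O, pyridine, DMAP) and the 8R epimer is inverted under Mitsunobu conditions (PPh3, DIAD, AcOH). Both give 30, where the route is rejoined.

3. Step 15. Poor facial selectivity is possible because both flanks of the ketone are bulky and the electron-poor ketone may also be reduced without the catalyst. Fallback: from 22, the two C8 epimers from step 13 are separated by chromatography. The 8S epimer is 24 and is acetylated as in step 16. The 8R epimer, the (8R)-alcohol F10, is converted with inversion into the same acetate by a Mitsunobu reaction (PPh3, DIAD, AcOH, THF, 0 °C). The route is rejoined at 25, and steps 14 and 15 are then not needed.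

**Further compounds**

F1 | step 9 | acyclic enol ether, (2S)-1-[(tert-butyldimethylsilyl)oxy]-2-methylpent-4-en-2-yl ether of (3S)-3,5-bis(triethylsilyloxy)-3-methylpent-1-en-2-ol | C=C(O[C@](C)(CO[Si](C)(C)C(C)(C)C)CC=C)[C@@](C)(O[Si](CC)(CC)CC)CCO[Si](CC)(CC)CC
F2 | step 19 | triol, (3S)-3-[(2S)-2-(hydroxymethyl)-2-methyl-2,3-dihydrofuran-5-yl]butane-1,3-diol | OC[C@]1(C)CC=C(O1)[C@@](C)(O)CCO
F3 | step 19 | mono-silyl ether, (2S)-2-[(2S)-2-(hydroxymethyl)-2-methyl-2,3-dihydrofuran-5-yl]-4-[(triethylsilyl)oxy]butan-2-ol | OC[C@]1(C)CC=C(O1)[C@@](C)(O)CCO[Si](CC)(CC)CC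
F4 | step 19 | C5 aldehyde, (2S)-5-[(2S)-2-hydroxy-4-(triethylsilyloxy)butan-2-yl]-2-methyl-2,3-dihydrofuran-2-carbaldehyde | O=C[C@]1(C)CC=C(O1)[C@@](C)(O)CCO[Si](CC)(CC)CC
F5 | step 19 | aldol silyl ether (3-bromo-4-iodobutenolide joined at C6 to C5; mixture at C5 and C6; 4S,10S) | BrC1=C(I)C(C(O[Si](CC)(CC)CC)[C@]2(C)CC=C(O2)[C@@](C)(O[Si](CC)(CC)CC)CCO[Si](CC)(CC)CC)OC1=O
F6 | step 19 | C8 alcohol of F5 | BrC1=C(I)C(C(O[Si](CC)(CC)CC)[C@]2(C)CC=C(O2)[C@@](C)(O[Si](CC)(CC)CC)CCO)OC1=O
F7 | step 19 | C8 aldehyde of F5 | BrC1=C(I)C(C(O[Si](CC)(CC)CC)[C@]2(C)CC=C(O2)[C@@](C)(O[Si](CC)(CC)CC)CC=O)OC1=O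
F8 | step 19 | macrocyclic carbinol (mixture at C5, C6 and C8; 4S,10S) | BrC1=C2C(C(O[Si](CC)(CC)CC)[C@]3(C)CC=C(O3)[C@@](C)(O[Si](CC)(CC)CC)CC2O)OC1=O
F9 | step 19 | ylidene carbinol (5E; both C8 epimers; 4S,10S) | BrC1=C2/C(=C\[C@]3(C)CC=C(O3)[C@@](C)(O[Si](CC)(CC)CC)CC2O)OC1=O
F10 | step 15 | (8R)-alcohol, C8 epimer of 24 | CC(C)(C)[Si](C)(C)OC[C@]1(C)CC=C(O1)[C@@](C)(O[Si](CC)(CC)CC)C[C@@H](O)C2=C(Br)C(=O)OC2
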